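## Analysis of the target

Compound 16 is a flavone: a benzene ring A fused to a 4-pyranone ring C (4H-chromen-4-one), with an aryl ring B on C2. Ring A carries oxygen on three of its four free positions (5-OH, 7-OMe, 8-OMe; only C6 is unsubstituted). Ring C carries a 3-methoxy group, and ring B is a 2',3'-catechol whose 2'-oxygen crowds the C2–C1' bond. The target has no stereocentre; the two sp3 carbons that the route creates (C2 and C3 of a flavanone) are transient, so their relative configuration needs no control. The sensitive parts are the catechol (easily oxidised to the ortho-quinone), the 5-hydroxyl hydrogen-bonded to the C4 carbonyl, and the vinylogous ester of ring C, which bases open to chalcones. The difficulty is differentiation and placement: three hydroxyls must end free beside three methyl ethers, and the 5,7,8-pattern of ring A must be set without leakage into the isomeric 5,6,7-pattern. The strategy rests on C4a of ring A, which lies ortho to O1, ortho to the 5-oxygen and para to the 7-methoxy group, and is the only free carbon next to O1. With C2–C3 of ring C held saturated, the C4 carbonyl can be delivered to C4a from a 3-aryl-3-aryloxy-2-methoxypropanoic acid whose substituents come from aldol and etherification chemistry.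

## Retrosynthetic reasoning

**16 ⇒ 15.** The last bonds made are three O–H bonds. In 15 the 5-, 2'- and 3'-oxygens are benzyl ethers, while the 3-, 7- and 8-oxygens are already the methyl ethers of the target. The two sets of oxygens are thus told apart by the protecting group alone, and the oxidation-prone catechol appears only in the final, neutral hydrogenolysis.

**15 ⇒ 13.** The C2=C3 double bond of 15 is taken back to the single bond of flavanone 13. This allows ring C to be assembled from sp3 carbons by carbonyl chemistry. The price is one dehydrogenation (through iodide 14) that must spare the benzyl ethers. The two stereocentres of 13 are erased here, so nothing earlier has to control them.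

**13 ⇒ 11.** Ring C is opened at the C4–C4a bond, giving acid 11 (activated in the forward sense as mixed anhydride 12). This bond is preferred to O1–C2 because the future C4a is the one position of the ring-A ether in 11 that is next to O1, flanked by a second oxygen, and para to a third. A tethered acyl group can go nowhere else. An O1–C2 closure would instead need an ortho-hydroxyaryl ketone made by an intermolecular acylation with two ring positions to choose from. The forward reaction must acylate that carbon under conditions mild enough for three benzyl ethers and the benzylic aryl ether.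

**11 ⇒ 10 ⇒ 9 ⇒ 7.** These are functional-group adjustments.
- The acid is carried as tert-butyl ester 10 and released by acid, because the 3-aryloxy group is a leaving group β to the carbonyl and base would invite its elimination.
- The 5-benzyl ether of 10 comes from phenol 9.
- The phenolic oxygen of 9 is traced to the formyl carbon of aldehyde 7 by Baeyer–Villiger oxidation through formate 8.
- Keeping that position as a formyl group up to 7 lets ring A enter as 6 with its oxygen pattern complete and no protecting-group exchange. It also keeps ring A electron-poor during the preceding etherification, where an electron-rich ring could be alkylated at carbon.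

**7 ⇒ 5 + 6.** The benzylic C–O bond (the future O1–C2) is cut, dividing the molecule into halves of similar size; it is formed by Mitsunobu etherification of alcohol 5 with phenol 6. In 6 the hydroxyl is flanked by a methoxy group and the formyl carbon lies between two unsubstituted positions. O1 must therefore end next to the 8-methoxy group, and the oxygen that replaces the formyl carbon ends at C5. The 5,7,8-pattern is fixed by the constitution of 6, not by a selective reaction.

**5 ⇒ 2 + 3.** The C2–C3 bond is cut by an aldol disconnection. Ester 3, as its lithium enolate 4, brings C3 with its methoxy group and C4 at the acid oxidation level; aldehyde 2 brings C2 with ring B. No selectivity is asked of this step.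

**2 ⇒ 1.** The benzyl ethers of ring B are put on the commercial catechol aldehyde 1 at the outset, so that one protecting group serves all three hydroxyls of the target.

## Alternatives that were turned down

**Alternative 1:** ring C by a hetero-Diels–Alder reaction of an ortho-quinone ketene.
- **Disconnection:** C3–C4 and O1–C2 are cut together. Flavone A1 (5-pivalate, ring-B bis(methoxymethyl) ether) divides into benzodioxinone A2, which carries ring A, and silyl enol ether A3, which carries C2, C3 and ring B.
- **Forward key step:** heating A2 causes cycloreversion of the acetonide and leaves ortho-quinone ketene A4. A3 adds across its O=C–C=C=O unit in a [4+2] sense, the ketene carbon bonding to the methoxy-bearing carbon and the ring oxygen to the silyloxy carbon. Elimination of the silyloxy group then aromatises ring C.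
- **For:** two ring bonds form in one operation and the flavone oxidation level is reached directly. On this point it is stronger than the chosen route, which needs the separate dehydrogenation of step 8. The ring-A pattern is fixed by A2.
- **Against:** A2 is a pentasubstituted benzene whose carboxyl carbon must be introduced on a ring-A phenol and then masked, steps the chosen route does not need. A4 is hindered on both flanks (pivalate beside the ketene carbon, methoxy beside the carbonyl), so dimerisation and capture by stray nucleophiles compete when the 2π partner is slow. A3 has oxygen donors on both alkene carbons that polarise it in opposite directions, and its ortho-substituted aryl group is twisted, so neither rate nor orientation is assured. The temperature needed is high for methoxymethyl ethers and a silyl enol ether.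
- **Comparison:** the chosen route makes the same two bonds one at a time (steps 3 and 7), with the orientation of the ring closure enforced by the tether in 11. It costs more linear steps, but each is ordinary.

**Alternative 2:** C2 brought in as carbon monoxide.
- **Disconnection:** C1'–C2, C2–C3 and O1–C2 are cut, leaving α-methoxy ketone A6, aryl iodide A7 and carbon monoxide A8 as the precursors of flavone A5.
- **Forward key step:** a zerovalent palladium catalyst with a wide-bite-angle bisphosphine inserts into A7 and takes up A8. The acylpalladium species acylates the enolate of A6 at carbon, and acid then condenses the ortho-hydroxyl with the new aryl ketone to close ring C.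
- **For:** it is the most convergent plan, with three bonds from three components and direct entry to the flavone level. In step count it is clearly stronger than the chosen route.
- **Against:** in A5 the 5-oxygen is a methyl ether and the catechol a methylene acetal. Freeing these while keeping the 3-, 7- and 8-methyl ethers needs a Lewis-acid cleavage that distinguishes the 5-methoxy from the 3-methoxy group (both flank the carbonyl) and also opens the dioxole. The enolate of A6 is α-alkoxylated and sits on a di-ortho-substituted aryl ketone, so C-acylation is hindered and the free phenoxide competes for the acyl group. A6 itself needs an intermolecular acylation of a ring-A phenol with two candidate positions.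
- **Comparison:** the chosen route gives up convergence for a secure end game: every hydroxyl of 16 is a benzyl ether removed in one hydrogenolysis, and the acylation position on ring A is dictated by the tether.

**Alternative 3:** ring A built by ring expansion of a cyclobutenone.
- **Disconnection:** the C4a–C5 bond is cut and ring A is traced back to the four carbons of hydroxycyclobutenone A10, itself from pyranone A11 and cyclobutenedione A12. The key-step product is quinol A9.
- **Forward key step:** heating A10 in xylene opens the four-membered ring to a dienylketene. The ketene carbon closes onto C5 of the pyranone in a 6π electrocyclisation, and tautomerisation gives A9.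
- **For:** the 5-hydroxyl arrives free and chelated, so the 8-hydroxyl can be methylated selectively without a protecting group on O5. On that point it is stronger than the chosen route, which spends steps 4 and 5 on O5. The ring-A oxygens are placed by construction.
- **Against:** A11 already contains ring B, ring C and the 3-methoxy group, so making it is a task comparable to making a flavone. Its metallation at C6 competes with nucleophilic attack on the pyranone. A9 is a para-quinol that oxidises readily to the quinone. Overall this is the longest sequence.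
- **Comparison:** the chosen route takes ring A from 6 with all its oxygens in place and puts its one uncertain bond formation into a single step on a substrate made by routine chemistry.

Key step: step 7

Remark on the chemistry: the two sp3 centres made in step 2 are not controlled. Compounds 5 and 7 to 13 are therefore handled as racemic mixtures of diastereomers, with one isomer drawn and named for each; both centres vanish in step 8.

## Route

Step 1
Reactants: 1 2,3-dihydroxybenzaldehyde
Product: 2 2,3-bis(benzyloxy)benzaldehyde
Conditions: BnBr (2.5 equiv), K2CO3, DMF, 60 °C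
Reagents that add atoms: benzyl bromide, BrCc1ccccc1
Why: Williamson etherification of both phenoxides by SN2 on the benzylic bromide; warming is used because the 2-hydroxyl is hydrogen-bonded to the formyl group and reacts more slowly.

Step 2
Reactants: 3 tert-butyl methoxyacetate; 2 2,3-bis(benzyloxy)benzaldehyde
Product: 5 tert-butyl 3-[2,3-bis(benzyloxy)phenyl]-3-hydroxy-2-methoxypropanoate (racemic diastereomer mixture; the (2RS,3SR) isomer is drawn), via lithium enolate 4 (not isolated)
Conditions: LiN(iPr)2, THF, −78 °C; then 2, −78 °C; AcOH quench
Reagents that add atoms: none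
Why: Directed aldol addition: the ester is fully deprotonated before the non-enolisable aldehyde is added, and the cold acetic acid quench prevents retro-aldol cleavage. Two stereocentres form without control, which is accepted because both are removed in step 8.

Step 3
Reactants: 5 tert-butyl 3-[2,3-bis(benzyloxy)phenyl]-3-hydroxy-2-methoxypropanoate; 6 3-hydroxy-4,5-dimethoxybenzaldehyde
Product: 7 tert-butyl 3-[2,3-bis(benzyloxy)phenyl]-3-(5-formyl-2,3-dimethoxyphenoxy)-2-methoxypropanoate (racemic diastereomer mixture; the (2RS,3RS) isomer is drawn)
Conditions: PPh3, DIAD (added slowly), toluene, 0 °C to rt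
Reagents that add atoms: none
Why: Mitsunobu etherification of a secondary benzylic alcohol by a phenol, with inversion at C3; the formyl group meta to the hydroxyl makes 6 acidic enough to protonate the betaine and keeps its ring from reacting as a carbon nucleophile. Any ionisation at the benzylic carbon would only change the diastereomer ratio, which is of no consequence.

Step 4
Reactants: 7 tert-butyl 3-[2,3-bis(benzyloxy)phenyl]-3-(5-formyl-2,3-dimethoxyphenoxy)-2-methoxypropanoate
Product: 9 tert-butyl 3-[2,3-bis(benzyloxy)phenyl]-3-(5-hydroxy-2,3-dimethoxyphenoxy)-2-methoxypropanoate (racemic diastereomer mixture; the (2RS,3RS) isomer is drawn), via aryl formate 8 (not isolated)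
Conditions: mCPBA, CH2Cl2, 0 °C to rt; then Et3N, MeOH, 0 °C
Reagents that add atoms: 3-chloroperoxybenzoic acid (mCPBA), OOC(=O)c1cccc(Cl)c1
Why: Baeyer–Villiger oxidation of an electron-rich benzaldehyde: the aryl group, which has a methoxy group para to the formyl carbon, migrates in the Criegee adduct to give formate 8, and mild methanolysis cleaves the formate without touching the tert-butyl ester. The alkaline H2O2 Dakin protocol is not used because the ring has no free hydroxyl ortho or para to the formyl group and base would endanger the β-aryloxy ester.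

Step 5
Reactants: 9 tert-butyl 3-[2,3-bis(benzyloxy)phenyl]-3-(5-hydroxy-2,3-dimethoxyphenoxy)-2-methoxypropanoate
Product: 10 tert-butyl 3-[2,3-bis(benzyloxy)phenyl]-3-[5-(benzyloxy)-2,3-dimethoxyphenoxy]-2-methoxypropanoate (racemic diastereomer mixture; the (2RS,3RS) isomer is drawn)
Conditions: BnBr, K2CO3, acetone, rt to 45 °C
Reagents that add atoms: benzyl bromide, BrCc1ccccc1
Why: Williamson etherification of the unhindered phenol; K2CO3 in acetone is too weak a base to deprotonate the ester α-carbon, so the β-aryloxy group should not be eliminated.

Step 6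
Reactants: 10 tert-butyl 3-[2,3-bis(benzyloxy)phenyl]-3-[5-(benzyloxy)-2,3-dimethoxyphenoxy]-2-methoxypropanoate
Product: 11 3-[2,3-bis(benzyloxy)phenyl]-3-[5-(benzyloxy)-2,3-dimethoxyphenoxy]-2-methoxypropanoic acid (racemic diastereomer mixture; the (2RS,3RS) isomer is drawn)
Conditions: CF3CO2H/CH2Cl2 (1:4), 0 °C
Reagents that add atoms: none
Why: Acidolysis of the tert-butyl ester by alkyl–oxygen cleavage, the tert-butyl cation leaving as 2-methylpropene; acid is chosen because hydroxide could expel the aryloxide from C3 by β-elimination. Benzyl aryl ethers should withstand dilute CF3CO2H at 0 °C.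

Step 7
Reactants: 11 3-[2,3-bis(benzyloxy)phenyl]-3-[5-(benzyloxy)-2,3-dimethoxyphenoxy]-2-methoxypropanoic acid
Product: 13 trans-5-(benzyloxy)-2-[2,3-bis(benzyloxy)phenyl]-3,7,8-trimethoxychroman-4-one (racemic; the (2S,3S) enantiomer is drawn; the cis isomer may accompany it), via mixed anhydride 12 (not isolated)
Conditions: (CF3CO)2O (3 equiv), CH2Cl2 (0.02 M), 0 °C to rt; aq NaHCO3
Reagents that add atoms: none
Why: Intramolecular Friedel–Crafts acylation, the ring-closing step of the known chroman-4-one synthesis from 3-aryloxypropanoic acids. The anhydride converts the acid into mixed anhydride 12, whose non-fluorinated acyl carbon (or the acylium ion derived from it) is attacked by the free carbon ortho to the ether oxygen of ring A, the future C4a; loss of a proton restores the arene and completes the C4–C4a bond. Ring C closes in a 6-exo-trig mode at the anhydride carbonyl (6-exo-dig if the free acylium ion is the electrophile). No stereocentre is created: C2 and C3 are carried over from 11, C3 can epimerise through the enol toward the trans isomer, and both centres are removed in step 8. The step needs regioselectivity, and the substrate supplies it: the attacked carbon is the only unsubstituted position next to the ether oxygen and is activated by that oxygen, by the ortho benzyloxy group and by the para methoxy group. The other free carbon of ring A cannot be reached by the tether, and closure onto ring B would give a five-membered indanone at a carbon activated by a single para oxygen. The benzyl ethers and the benzylic aryl ether are spared by working cold and dilute, with no Lewis or mineral acid and only the CF3CO2H that the reaction itself releases.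

Step 8
Reactants: 13 trans-5-(benzyloxy)-2-[2,3-bis(benzyloxy)phenyl]-3,7,8-trimethoxychroman-4-one
Product: 15 5-(benzyloxy)-2-[2,3-bis(benzyloxy)phenyl]-3,7,8-trimethoxy-4H-chromen-4-one, via 3-iodoflavanone 14 (not isolated)
Conditions: I2 (0.2 equiv), DMSO, 120 °C
Reagents that add atoms: none
Why: Dehydrogenation of a flavanone to a flavone with iodine in DMSO: the enol of the C4 ketone is iodinated at C3, loss of HI across C2–C3 gives the chromone, and DMSO reoxidises HI to I2. Both stereocentres disappear, and any 5-O-debenzylated flavone formed by the transient HI would converge on 16 in step 9.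

Step 9
Reactants: 15 5-(benzyloxy)-2-[2,3-bis(benzyloxy)phenyl]-3,7,8-trimethoxy-4H-chromen-4-one
Product: 16 5,2',3'-trihydroxy-3,7,8-trimethoxyflavone [2-(2,3-dihydroxyphenyl)-5-hydroxy-3,7,8-trimethoxy-4H-chromen-4-one]
Conditions: H2 (1 atm), 10% Pd/C, EtOAc–MeOH, rt; filtration and concentration under argon
Reagents that add atoms: none
Why: Hydrogenolysis of the three benzyl aryl ethers over palladium on carbon under neutral conditions; the methyl ethers are inert and the C2=C3 bond, part of a vinylogous ester, should not be reduced under one atmosphere of hydrogen.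

## Compound list

1 | 2,3-dihydroxybenzaldehyde | O=Cc1cccc(O)c1O | starting material
2 | 2,3-bis(benzyloxy)benzaldehyde | O=Cc1cccc(OCc2ccccc2)c1OCc1ccccc1 | intermediate
3 | tert-butyl methoxyacetate | COCC(=O)OC(C)(C)C | starting material
4 | lithium 1-tert-butoxy-2-methoxyethen-1-olate (chelated geometry drawn, methoxy and O–Li on the same side; geometry of no consequence) | [Li+].CO/C=C(\[O-])OC(C)(C)C | intermediate
5 | tert-butyl 3-[2,3-bis(benzyloxy)phenyl]-3-hydroxy-2-methoxypropanoate (racemic diastereomer mixture; (2RS,3SR) isomer drawn as 2S,3R) | O[C@H](c1cccc(OCc2ccccc2)c1OCc1ccccc1)[C@H](OC)C(=O)OC(C)(C)C | intermediate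
6 | 3-hydroxy-4,5-dimethoxybenzaldehyde | COc1cc(C=O)cc(O)c1OC | starting material
7 | tert-butyl 3-[2,3-bis(benzyloxy)phenyl]-3-(5-formyl-2,3-dimethoxyphenoxy)-2-methoxypropanoate (racemic diastereomer mixture; (2RS,3RS) isomer drawn as 2S,3S) | COc1cc(C=O)cc(O[C@@H](c2cccc(OCc3ccccc3)c2OCc2ccccc2)[C@H](OC)C(=O)OC(C)(C)C)c1OC | intermediate
8 | tert-butyl 3-[2,3-bis(benzyloxy)phenyl]-3-[5-(formyloxy)-2,3-dimethoxyphenoxy]-2-methoxypropanoate (racemic diastereomer mixture; (2RS,3RS) isomer drawn) | COc1cc(OC=O)cc(O[C@@H](c2cccc(OCc3ccccc3)c2OCc2ccccc2)[C@H](OC)C(=O)OC(C)(C)C)c1OC | intermediate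
9 | tert-butyl 3-[2,3-bis(benzyloxy)phenyl]-3-(5-hydroxy-2,3-dimethoxyphenoxy)-2-methoxypropanoate (racemic diastereomer mixture; (2RS,3RS) isomer drawn) | COc1cc(O)cc(O[C@@H](c2cccc(OCc3ccccc3)c2OCc2ccccc2)[C@H](OC)C(=O)OC(C)(C)C)c1OC | intermediate
10 | tert-butyl 3-[2,3-bis(benzyloxy)phenyl]-3-[5-(benzyloxy)-2,3-dimethoxyphenoxy]-2-methoxypropanoate (racemic diastereomer mixture; (2RS,3RS) isomer drawn) | COc1cc(OCc2ccccc2)cc(O[C@@H](c2cccc(OCc3ccccc3)c2OCc2ccccc2)[C@H](OC)C(=O)OC(C)(C)C)c1OC | intermediate
11 | 3-[2,3-bis(benzyloxy)phenyl]-3-[5-(benzyloxy)-2,3-dimethoxyphenoxy]-2-methoxypropanoic acid (racemic diastereomer mixture; (2RS,3RS) isomer drawn) | COc1cc(OCc2ccccc2)cc(O[C@@H](c2cccc(OCc3ccccc3)c2OCc2ccccc2)[C@H](OC)C(=O)O)c1OC | intermediate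
12 | 3-[2,3-bis(benzyloxy)phenyl]-3-[5-(benzyloxy)-2,3-dimethoxyphenoxy]-2-methoxypropanoic trifluoroacetic anhydride (racemic diastereomer mixture; (2RS,3RS) isomer drawn) | COc1cc(OCc2ccccc2)cc(O[C@@H](c2cccc(OCc3ccccc3)c2OCc2ccccc2)[C@H](OC)C(=O)OC(=O)C(F)(F)F)c1OC | intermediate
13 | trans-5-(benzyloxy)-2-[2,3-bis(benzyloxy)phenyl]-3,7,8-trimethoxychroman-4-one (racemic; (2S,3S) enantiomer drawn) | COc1cc(OCc2ccccc2)c2C(=O)[C@@H](OC)[C@H](c3cccc(OCc4ccccc4)c3OCc3ccccc3)Oc2c1OC | intermediate
14 | 5-(benzyloxy)-2-[2,3-bis(benzyloxy)phenyl]-3-iodo-3,7,8-trimethoxychroman-4-one (racemic; either configuration at C3; C2 drawn as in 13) | COc1cc(OCc2ccccc2)c2C(=O)C(I)(OC)[C@H](c3cccc(OCc4ccccc4)c3OCc3ccccc3)Oc2c1OC | intermediate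
15 | 5-(benzyloxy)-2-[2,3-bis(benzyloxy)phenyl]-3,7,8-trimethoxy-4H-chromen-4-one | COc1cc(OCc2ccccc2)c2c(=O)c(OC)c(-c3cccc(OCc4ccccc4)c3OCc3ccccc3)oc2c1OC | intermediate
16 | 5,2',3'-trihydroxy-3,7,8-trimethoxyflavone | COc1cc(O)c2c(=O)c(OC)c(-c3cccc(O)c3O)oc2c1OC | target

## Step count and least certain steps

Total: 9 steps. Longest linear sequence: 9 steps (1 to 16); 3 and 6 enter as bought components.

**Step 7 (key step).**
- What may go wrong: acid-promoted ionisation of the benzylic C3–O bond of 11 or 12, which the ortho-benzyloxy group of ring B assists. This would release the ring-A phenol fragment and let it recombine through carbon. A lesser risk is loss of the 5-O-benzyl group once it sits peri to the new carbonyl.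
- Fallback: form the aryl ketone bond first, on a simple ring-A ether with no benzylic C–O bond to lose, and close ring C at O1–C2 afterwards. It sets out from 6 and 2.
- Phenol 6 is converted with MOMCl and iPr2NEt into 3,4-dimethoxy-5-(methoxymethoxy)benzaldehyde F1. Baeyer–Villiger oxidation with mCPBA gives 3,4-dimethoxy-5-(methoxymethoxy)phenyl formate F2, which methanolysis turns into 3,4-dimethoxy-5-(methoxymethoxy)phenol F3. Benzylation gives 5-(benzyloxy)-1,2-dimethoxy-3-(methoxymethoxy)benzene F4.
- Lithiation with n-BuLi in THF at 0 °C, directed to the carbon between the methoxymethoxy and benzyloxy groups, gives [6-(benzyloxy)-3,4-dimethoxy-2-(methoxymethoxy)phenyl]lithium F5. N,2-dimethoxy-N-methylacetamide acylates it to 1-[6-(benzyloxy)-3,4-dimethoxy-2-(methoxymethoxy)phenyl]-2-methoxyethan-1-one F6. HCl in MeOH removes the methoxymethyl group and leaves 1-[6-(benzyloxy)-2-hydroxy-3,4-dimethoxyphenyl]-2-methoxyethan-1-one F7.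
- Claisen–Schmidt condensation of F7 with 2 (KOH, EtOH) gives (Z)-1-[6-(benzyloxy)-2-hydroxy-3,4-dimethoxyphenyl]-3-[2,3-bis(benzyloxy)phenyl]-2-methoxyprop-2-en-1-one F8. I2 in DMSO cyclises F8 by oxa-Michael addition and dehydrogenates ring C, so the fallback comes back to the route at 15.

**Step 3.**
- What may go wrong: β-elimination from the oxyphosphonium intermediate to the α-methoxycinnamate. The α-hydrogen is activated by the ester, and substitution at the hindered benzylic carbon is slow.
- Fallback: make the C3–O bond by epoxide opening, setting out from 2 and 6. Darzens condensation of 2 with tert-butyl chloroacetate (KOtBu, THF, 0 °C) gives tert-butyl trans-3-[2,3-bis(benzyloxy)phenyl]oxirane-2-carboxylate F9. The phenoxide of 6 (Cs2CO3, DMF, 60 °C) opens the epoxide at the benzylic carbon with inversion to give tert-butyl (2RS,3RS)-3-[2,3-bis(benzyloxy)phenyl]-3-(5-formyl-2,3-dimethoxyphenoxy)-2-hydroxypropanoate F10. O-methylation with Me3OBF4 and 1,8-bis(dimethylamino)naphthalene then gives 7 as its (2RS,3RS) diastereomer, where the fallback rejoins the route.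

**Step 6.**
- What may go wrong: alkylation of the very electron-rich ring A by the tert-butyl cation, or acid cleavage at the benzylic ether. A cation scavenger is the first remedy at the level of conditions.
- Fallback: reach the acid by a reduction–oxidation detour that never generates a carbocation, setting out from 10. LiAlH4 (THF, 0 °C) reduces the ester to (2RS,3SR)-3-[2,3-bis(benzyloxy)phenyl]-3-[5-(benzyloxy)-2,3-dimethoxyphenoxy]-2-methoxypropan-1-ol F11 (same relative configuration as 10; the C2 descriptor changes by the priority rules only). Oxidation with catalytic TEMPO and PhI(OAc)2 in MeCN–H2O passes through (2RS,3RS)-3-[2,3-bis(benzyloxy)phenyl]-3-[5-(benzyloxy)-2,3-dimethoxyphenoxy]-2-methoxypropanal F12 and ends at acid 11.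

**Step 8.**
- What may go wrong: slow iodination at the methoxy-bearing C3, so that conversion stalls, and competing iodination of ring A at C6. Ring opening to the chalcone is not a dead end under these conditions.
- Fallback: a palladium-mediated dehydrogenation through an isolated enol ether, setting out from 13. TMSOTf and Et3N (CH2Cl2, 0 °C) give 5-(benzyloxy)-2-[2,3-bis(benzyloxy)phenyl]-3,7,8-trimethoxy-4-[(trimethylsilyl)oxy]-2H-chromene F13. Stoichiometric Pd(OAc)2 in MeCN (Saegusa–Ito oxidation: a divalent palladium enolate loses the C2 hydrogen by β-hydride elimination) then gives 15.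

## Further compounds

F1 | step 7 | 3,4-dimethoxy-5-(methoxymethoxy)benzaldehyde | COCOc1cc(C=O)cc(OC)c1OC
F2 | step 7 | 3,4-dimethoxy-5-(methoxymethoxy)phenyl formate | COCOc1cc(OC=O)cc(OC)c1OC
F3 | step 7 | 3,4-dimethoxy-5-(methoxymethoxy)phenol | COCOc1cc(O)cc(OC)c1OC
F4 | step 7 | 5-(benzyloxy)-1,2-dimethoxy-3-(methoxymethoxy)benzene | COCOc1cc(OCc2ccccc2)cc(OC)c1OC
F5 | step 7 | [6-(benzyloxy)-3,4-dimethoxy-2-(methoxymethoxy)phenyl]lithium | [Li]c1c(OCOC)c(OC)c(OC)cc1OCc1ccccc1
F6 | step 7 | 1-[6-(benzyloxy)-3,4-dimethoxy-2-(methoxymethoxy)phenyl]-2-methoxyethan-1-one | COCOc1c(C(=O)COC)c(OCc2ccccc2)cc(OC)c1OC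
F7 | step 7 | 1-[6-(benzyloxy)-2-hydroxy-3,4-dimethoxyphenyl]-2-methoxyethan-1-one | COCC(=O)c1c(O)c(OC)c(OC)cc1OCc1ccccc1
F8 | step 7 | (Z)-1-[6-(benzyloxy)-2-hydroxy-3,4-dimethoxyphenyl]-3-[2,3-bis(benzyloxy)phenyl]-2-methoxyprop-2-en-1-one | CO/C(=C\c1cccc(OCc2ccccc2)c1OCc1ccccc1)C(=O)c1c(O)c(OC)c(OC)cc1OCc1ccccc1
F9 | step 3 | tert-butyl trans-3-[2,3-bis(benzyloxy)phenyl]oxirane-2-carboxylate (racemic; (2S,3R) enantiomer drawn) | CC(C)(C)OC(=O)[C@H]1O[C@@H]1c1cccc(OCc2ccccc2)c1OCc1ccccc1
F10 | step 3 | tert-butyl (2RS,3RS)-3-[2,3-bis(benzyloxy)phenyl]-3-(5-formyl-2,3-dimethoxyphenoxy)-2-hydroxypropanoate (racemic; (2S,3S) enantiomer drawn) | COc1cc(C=O)cc(O[C@@H](c2cccc(OCc3ccccc3)c2OCc2ccccc2)[C@H](O)C(=O)OC(C)(C)C)c1OC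
F11 | step 6 | (2RS,3SR)-3-[2,3-bis(benzyloxy)phenyl]-3-[5-(benzyloxy)-2,3-dimethoxyphenoxy]-2-methoxypropan-1-ol (racemic; (2R,3S) enantiomer drawn) | COc1cc(OCc2ccccc2)cc(O[C@@H](c2cccc(OCc3ccccc3)c2OCc2ccccc2)[C@H](OC)CO)c1OC
F12 | step 6 | (2RS,3RS)-3-[2,3-bis(benzyloxy)phenyl]-3-[5-(benzyloxy)-2,3-dimethoxyphenoxy]-2-methoxypropanal (racemic; (2S,3S) enantiomer drawn) | COc1cc(OCc2ccccc2)cc(O[C@@H](c2cccc(OCc3ccccc3)c2OCc2ccccc2)[C@H](OC)C=O)c1OC
F13 | step 8 | 5-(benzyloxy)-2-[2,3-bis(benzyloxy)phenyl]-3,7,8-trimethoxy-4-[(trimethylsilyl)oxy]-2H-chromene (racemic; (2S) enantiomer drawn) | COc1cc(OCc2ccccc2)c2C(O[Si](C)(C)C)=C(OC)[C@H](c3cccc(OCc4ccccc4)c3OCc3ccccc3)Oc2c1OC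
A1 | alternative 1 | 2-[2,3-bis(methoxymethoxy)phenyl]-3,7,8-trimethoxy-4-oxo-4H-chromen-5-yl pivalate | COc1cc(OC(=O)C(C)(C)C)c2c(=O)c(OC)c(-c3cccc(OCOC)c3OCOC)oc2c1OC
A2 | alternative 1 | 7,8-dimethoxy-2,2-dimethyl-4-oxo-4H-1,3-benzodioxin-5-yl pivalate | COc1cc(OC(=O)C(C)(C)C)c2C(=O)OC(C)(C)Oc2c1OC
A3 | alternative 1 | (Z)-{1-[2,3-bis(methoxymethoxy)phenyl]-2-methoxyethenyl}oxy(trimethyl)silane | CO/C=C(\O[Si](C)(C)C)c1cccc(OCOC)c1OCOC
A4 | alternative 1 | 3,4-dimethoxy-5-oxo-6-(oxomethylidene)cyclohexa-1,3-dien-1-yl pivalate | O=C=C1C(OC(=O)C(C)(C)C)=CC(OC)=C(OC)C1=O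
A5 | alternative 2 | 2-(1,3-benzodioxol-4-yl)-3,5,7,8-tetramethoxy-4H-chromen-4-one | COc1cc(OC)c2c(=O)c(OC)c(-c3cccc4OCOc34)oc2c1OC
A6 | alternative 2 | 1-(2-hydroxy-3,4,6-trimethoxyphenyl)-2-methoxyethan-1-one | COCC(=O)c1c(O)c(OC)c(OC)cc1OC
A7 | alternative 2 | 4-iodo-1,3-benzodioxole | Ic1cccc2OCOc12
A8 | alternative 2 | carbon monoxide | [C-]#[O+]
A9 | alternative 3 | 2-[2,3-bis(benzyloxy)phenyl]-5,8-dihydroxy-3,7-dimethoxy-4H-chromen-4-one | COc1cc(O)c2c(=O)c(OC)c(-c3cccc(OCc4ccccc4)c3OCc5ccccc5)oc2c1O
A10 | alternative 3 | 2-[2,3-bis(benzyloxy)phenyl]-6-(1-hydroxy-2-methoxy-4-oxocyclobut-2-en-1-yl)-3-methoxy-4H-pyran-4-one (racemic; one enantiomer drawn) | COC1=CC(=O)[C@@]1(O)c1cc(=O)c(OC)c(-c2cccc(OCc3ccccc3)c2OCc2ccccc2)o1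
A11 | alternative 3 | 2-[2,3-bis(benzyloxy)phenyl]-3-methoxy-4H-pyran-4-one | O=c1ccoc(-c2cccc(OCc3ccccc3)c2OCc2ccccc2)c1OC
A12 | alternative 3 | 3-methoxycyclobut-3-ene-1,2-dione | COC1=CC(=O)C1=O
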